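## Retrosynthetic overview

1. The E-styrenyl bond is cut between ring A and the butenyl chain: aryllithium 14 (from bromochromene 13, ring A made by classical chromenylation) plus aldehyde 9, then E1 dehydration.
2. The stereocentre is set first, by an iminium-catalysed Friedel–Crafts addition of symmetric 3,5-dimethoxyphenol to crotonaldehyde. The phenol oxygen and the one remaining ortho carbon then carry ring B, so its regiochemistry is fixed.
3. The pyran of ring B is not closed as a pyran. It is built as a five-membered 2,2-dimethyl-3-methylidene-2,3-dihydrobenzofuran and enlarged in the last step: the exocyclic carbon is moved into the C3–aryl bond by hydroboration and a triflate-triggered 1,2-aryl shift.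
4. Enabling feature: ring-fusion carbon C4a of ring B is ortho to O1 and to C5–OMe and para to C7–OMe (phloroglucinol ring), so it is an outstanding migrating carbon. C2 is quaternary, so the only ring olefin that can form is C3=C4.
5. Ring order: pyran of ring A (step 6), five-membered ring on ring B (step 3), six-membered pyran of ring B (step 9).

Key step: step 9

Remark: the target is the (S,E) isomer. Compounds 3, 7, 15, 16, 18, 19 and 20 each carry one extra, uncontrolled stereocentre that is destroyed later, and are used as pairs of epimers.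

## Route

Step 1
Reactants: 1 3,5-dimethoxyphenol; 2 (E)-but-2-enal
Product: 4 (3S)-3-(2-hydroxy-4,6-dimethoxyphenyl)butan-1-ol, via lactol 3 (not isolated)
Conditions: (R)-2-[diphenyl(trimethylsilyloxy)methyl]pyrrolidine (20 mol%), PhCO2H (20 mol%), toluene, 0 °C; then EtOH, NaBH4, 0 °C
Reagents that add atoms: none
Why: Iminium-catalysed Friedel–Crafts alkylation of an electron-rich phenol by an enal with hemiacetal trapping is a known reaction type for naphthols and polyalkoxyphenols; the CPh2(OTMS) group of the (R)-catalyst shields one face of the E-iminium ion, so the equivalent ortho carbons of 1 should add to the Si face of C3 of the enal and set the (S) centre, and NaBH4 then reduces the lactol through its open aldehyde form to the diol.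

Step 2
Reactants: 4 (3S)-3-(2-hydroxy-4,6-dimethoxyphenyl)butan-1-ol; 5 3-bromo-3-methylbutan-2-one
Product: 6 3-{2-[(2S)-4-hydroxybutan-2-yl]-3,5-dimethoxyphenoxy}-3-methylbutan-2-one
Conditions: Cs2CO3, DMF, 50 °C
Reagents that add atoms: none
Why: Williamson-type O-alkylation, in which Cs2CO3 deprotonates only the phenol and the phenoxide displaces bromide from the carbonyl-activated tertiary carbon of 5 (as in aryloxyisobutyrate syntheses), leaving the primary alcohol and the stereocentre untouched.

Step 3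
Reactants: 6 3-{2-[(2S)-4-hydroxybutan-2-yl]-3,5-dimethoxyphenoxy}-3-methylbutan-2-one
Product: 8 (3S)-3-(4,6-dimethoxy-2,2-dimethyl-3-methylidene-2,3-dihydro-1-benzofuran-7-yl)butan-1-ol, via tertiary carbinol 7 (not isolated)
Conditions: TsOH·H2O (5 mol%), toluene, 4 Å molecular sieves, 50 °C, dilute
Reagents that add atoms: none
Why: Acid-catalysed cyclodehydration of an α-aryloxy ketone (intramolecular Friedel–Crafts hydroxyalkylation, the classical benzofuran synthesis) can only occur at the one free ortho carbon, which is ortho/para to three oxygen substituents, and carbinol 7 then loses water toward its methyl group because the quaternary C2 carries no hydrogen, so the exocyclic alkene is the only possible olefin.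

Step 4
Reactants: 8 (3S)-3-(4,6-dimethoxy-2,2-dimethyl-3-methylidene-2,3-dihydro-1-benzofuran-7-yl)butan-1-ol
Product: 9 (3S)-3-(4,6-dimethoxy-2,2-dimethyl-3-methylidene-2,3-dihydro-1-benzofuran-7-yl)butanal
Conditions: Dess–Martin periodinane, pyridine, CH2Cl2, 0 °C to rt
Reagents that add atoms: none
Why: Dess–Martin oxidation of a primary alcohol under pyridine buffering should spare the acid-sensitive exocyclic alkene, and the stereocentre is β to the new carbonyl and cannot epimerize by enolization.

Step 5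
Reactants: 1 3,5-dimethoxyphenol
Product: 10 2-bromo-3,5-dimethoxyphenol
Conditions: NBS (1.0 equiv), i-Pr2NH (10 mol%), CH2Cl2, −78 °C to 0 °C
Reagents that add atoms: N-bromosuccinimide, O=C1CCC(=O)N1Br
Why: Amine-mediated ortho-selective electrophilic bromination of a phenol; the two ortho carbons of 1 are equivalent, so a single ortho mono-bromide is expected and any para isomer is removed by chromatography.

Step 6
Reactants: 10 2-bromo-3,5-dimethoxyphenol; 11 3-methylbut-2-enal
Product: 13 8-bromo-5,7-dimethoxy-2,2-dimethyl-2H-chromene, via ortho-quinone methide 12 (not isolated)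
Conditions: PhB(OH)2 (1.0 equiv, recovered), AcOH (cat.), toluene, reflux, Dean–Stark
Reagents that add atoms: none
Why: Boronic-acid-templated ortho-specific condensation of a phenol with an enal gives the ortho-quinone methide, which closes by oxa-6π electrocyclization (classical 2,2-dimethyl-2H-chromene synthesis); C6 of 10 is the only free ortho carbon, so bromine ends up at C8.

Step 7
Reactants: 9 (3S)-3-(4,6-dimethoxy-2,2-dimethyl-3-methylidene-2,3-dihydro-1-benzofuran-7-yl)butanal; 13 8-bromo-5,7-dimethoxy-2,2-dimethyl-2H-chromene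
Product: 17 8-[(1E,3S)-3-(4,6-dimethoxy-2,2-dimethyl-3-methylidene-2,3-dihydro-1-benzofuran-7-yl)but-1-en-1-yl]-5,7-dimethoxy-2,2-dimethyl-2H-chromene, via aryllithium 14 (not isolated), via lithium alkoxide 15 (not isolated), via mesylate 16 (not isolated)
Conditions: 13, n-BuLi, THF, −78 °C; add 9, −78 °C; then MsCl, Et3N, −78 °C to rt
Reagents that add atoms: none
Why: Bromine–lithium exchange, 1,2-addition of the aryllithium to the aldehyde and in-flask mesylation, after which the benzylic sulfonate flanked by two ortho oxygens should ionize at once and lose a proton from its only β-CH2 (E1) to give the conjugated E-alkene; the carbinol epimers converge and the (S) centre is not adjacent to any ionic carbon.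

Step 8
Reactants: 17 8-[(1E,3S)-3-(4,6-dimethoxy-2,2-dimethyl-3-methylidene-2,3-dihydro-1-benzofuran-7-yl)but-1-en-1-yl]-5,7-dimethoxy-2,2-dimethyl-2H-chromene
Product: 19 {7-[(2S,3E)-4-(5,7-dimethoxy-2,2-dimethyl-2H-chromen-8-yl)but-3-en-2-yl]-4,6-dimethoxy-2,2-dimethyl-2,3-dihydro-1-benzofuran-3-yl}methanol (both C3 epimers), via alkylborane 18 (not isolated)
Conditions: 9-BBN (1.3 equiv), THF, 0 °C to rt; then aq NaOH, H2O2, 0 °C
Reagents that add atoms: hydrogen peroxide, OO
Why: Anti-Markovnikov hydroboration–oxidation, in which 9-BBN is expected to add only to the 1,1-disubstituted exocyclic alkene (boron on the unhindered CH2) because the two 1,2-disubstituted, aryl-conjugated and sterically screened alkenes react far more slowly; the new C3 centre is not controlled and both epimers are used because it becomes sp2 in step 9.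

Step 9
Reactants: 19 {7-[(2S,3E)-4-(5,7-dimethoxy-2,2-dimethyl-2H-chromen-8-yl)but-3-en-2-yl]-4,6-dimethoxy-2,2-dimethyl-2,3-dihydro-1-benzofuran-3-yl}methanol
Product: 21 8,8'-[(1E,3S)-but-1-ene-1,3-diyl]bis(5,7-dimethoxy-2,2-dimethyl-2H-chromene), via triflate 20 (not isolated)
Conditions: Tf2O (1.2 equiv), 2,6-di-tert-butyl-4-methylpyridine (3 equiv), CH2Cl2, −78 °C to 0 °C
Reagents that add atoms: none
Why: O-Triflation gives 20, whose ionization is assisted from the back by the aryl ipso carbon C3a; the bridged phenonium-type ion opens at the old C3–C3a bond, so the former exocyclic CH2 is inserted between C3 and the arene, the five-membered O1–C2–C3–C3a–C7a ring becomes the six-membered pyran, and proton loss (directly from the new C4 or after a 1,2-hydride shift to the benzylic 4-chromanyl cation) gives the conjugated C3=C4 bond. The closest known reaction types are the Wagner–Meerwein/Demjanov ring enlargement of benzo-fused cycloalkylmethyl sulfonates and diazonium ions by migration of the aryl ring bond (1-indanylmethyl to 2-tetralyl and 1,2-dihydronaphthalene systems) and the phenonium solvolysis of 2-arylalkyl sulfonates. No new ring-closing bond is made: the pyran arises by a suprafacial 1,2-shift of the aryl carbon through a three-membered (Ar1-3, 3-exo-tet) bridged ion. No stereocentre is created; the uncontrolled C3 centre of 19 becomes sp2 and the (S) centre is remote from the cationic carbons. The step needs aryl migration to win over 1,2-hydride shift, E2 loss of triflic acid and migration of C2, and proton loss into the ring; this is secured by the ipso carbon being ortho to O1 and to the 4-OMe carbon and para to the 6-OMe carbon, by the quaternary C2 that leaves C3=C4 as the only possible ring olefin, and by a hindered non-nucleophilic base.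

## Compound list

1 | 3,5-dimethoxyphenol | COc1cc(O)cc(OC)c1 | starting material
2 | (E)-but-2-enal | C/C=C/C=O | starting material
3 | (4S)-5,7-dimethoxy-4-methyl-3,4-dihydro-2H-chromen-2-ol (both C2 epimers) | OC1C[C@H](C)c2c(OC)cc(OC)cc2O1 | intermediate (not isolated)
4 | (3S)-3-(2-hydroxy-4,6-dimethoxyphenyl)butan-1-ol | OCC[C@H](C)c1c(O)cc(OC)cc1OC | intermediate
5 | 3-bromo-3-methylbutan-2-one | CC(=O)C(C)(C)Br | starting material
6 | 3-{2-[(2S)-4-hydroxybutan-2-yl]-3,5-dimethoxyphenoxy}-3-methylbutan-2-one | OCC[C@H](C)c1c(OC(C)(C)C(C)=O)cc(OC)cc1OC | intermediate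
7 | (3S)-3-(3-hydroxy-4,6-dimethoxy-2,2,3-trimethyl-2,3-dihydro-1-benzofuran-7-yl)butan-1-ol (both C3 epimers) | OCC[C@H](C)c1c(OC)cc(OC)c2c1OC(C)(C)C2(C)O | intermediate (not isolated)
8 | (3S)-3-(4,6-dimethoxy-2,2-dimethyl-3-methylidene-2,3-dihydro-1-benzofuran-7-yl)butan-1-ol | OCC[C@H](C)c1c(OC)cc(OC)c2c1OC(C)(C)C2=C | intermediate
9 | (3S)-3-(4,6-dimethoxy-2,2-dimethyl-3-methylidene-2,3-dihydro-1-benzofuran-7-yl)butanal | O=CC[C@H](C)c1c(OC)cc(OC)c2c1OC(C)(C)C2=C | intermediate
10 | 2-bromo-3,5-dimethoxyphenol | Oc1cc(OC)cc(OC)c1Br | intermediate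
11 | 3-methylbut-2-enal | CC(C)=CC=O | starting material
12 | 2-bromo-3,5-dimethoxy-6-(3-methylbut-2-en-1-ylidene)cyclohexa-2,4-dien-1-one | O=C1C(Br)=C(OC)C=C(OC)C1=CC=C(C)C | intermediate (not isolated)
13 | 8-bromo-5,7-dimethoxy-2,2-dimethyl-2H-chromene | COc1cc(OC)c(Br)c2c1C=CC(C)(C)O2 | intermediate
14 | (5,7-dimethoxy-2,2-dimethyl-2H-chromen-8-yl)lithium | COc1cc(OC)c([Li])c2c1C=CC(C)(C)O2 | intermediate (not isolated)
15 | lithium (3S)-3-(4,6-dimethoxy-2,2-dimethyl-3-methylidene-2,3-dihydro-1-benzofuran-7-yl)-1-(5,7-dimethoxy-2,2-dimethyl-2H-chromen-8-yl)butan-1-olate (both C1 epimers) | COc1cc(OC)c(C(O[Li])C[C@H](C)c3c(OC)cc(OC)c4c3OC(C)(C)C4=C)c2c1C=CC(C)(C)O2 | intermediate (not isolated)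
16 | (3S)-3-(4,6-dimethoxy-2,2-dimethyl-3-methylidene-2,3-dihydro-1-benzofuran-7-yl)-1-(5,7-dimethoxy-2,2-dimethyl-2H-chromen-8-yl)butyl methanesulfonate (both C1 epimers) | COc1cc(OC)c(C(OS(C)(=O)=O)C[C@H](C)c3c(OC)cc(OC)c4c3OC(C)(C)C4=C)c2c1C=CC(C)(C)O2 | intermediate (not isolated)
17 | 8-[(1E,3S)-3-(4,6-dimethoxy-2,2-dimethyl-3-methylidene-2,3-dihydro-1-benzofuran-7-yl)but-1-en-1-yl]-5,7-dimethoxy-2,2-dimethyl-2H-chromene | COc1cc(OC)c(/C=C/[C@H](C)c3c(OC)cc(OC)c4c3OC(C)(C)C4=C)c2c1C=CC(C)(C)O2 | intermediate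
18 | 9-({7-[(2S,3E)-4-(5,7-dimethoxy-2,2-dimethyl-2H-chromen-8-yl)but-3-en-2-yl]-4,6-dimethoxy-2,2-dimethyl-2,3-dihydro-1-benzofuran-3-yl}methyl)-9-borabicyclo[3.3.1]nonane (both C3 epimers) | COc1cc(OC)c(/C=C/[C@H](C)c3c(OC)cc(OC)c4c3OC(C)(C)C4CB5C6CCCC5CCC6)c2c1C=CC(C)(C)O2 | intermediate (not isolated)
19 | {7-[(2S,3E)-4-(5,7-dimethoxy-2,2-dimethyl-2H-chromen-8-yl)but-3-en-2-yl]-4,6-dimethoxy-2,2-dimethyl-2,3-dihydro-1-benzofuran-3-yl}methanol (both C3 epimers) | COc1cc(OC)c(/C=C/[C@H](C)c3c(OC)cc(OC)c4c3OC(C)(C)C4CO)c2c1C=CC(C)(C)O2 | intermediate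
20 | {7-[(2S,3E)-4-(5,7-dimethoxy-2,2-dimethyl-2H-chromen-8-yl)but-3-en-2-yl]-4,6-dimethoxy-2,2-dimethyl-2,3-dihydro-1-benzofuran-3-yl}methyl trifluoromethanesulfonate (both C3 epimers) | COc1cc(OC)c(/C=C/[C@H](C)c3c(OC)cc(OC)c4c3OC(C)(C)C4COS(=O)(=O)C(F)(F)F)c2c1C=CC(C)(C)O2 | intermediate (not isolated)
21 | 8,8'-[(1E,3S)-but-1-ene-1,3-diyl]bis(5,7-dimethoxy-2,2-dimethyl-2H-chromene) | COc1cc(OC)c(/C=C/[C@H](C)c2c(OC)cc(OC)c3c2OC(C)(C)C=C3)c2c1C=CC(C)(C)O2 | target

## Step count and risks

Total step count: 9. Longest linear sequence: 7 (steps 1, 2, 3, 4, 7, 8, 9).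

Steps most likely to fail:

Step 9. The aryl shift may lose to a 1,2-hydride shift or to E2 loss of triflic acid (both return alkene 17, which can be recycled through step 8), and the acid set free may oligomerize the electron-rich alkenes. The fallback moves the ring enlargement to the ketone oxidation level and ahead of the fragment union. It sets out from 8. PhI(OH)OTs (a trivalent iodine reagent) in aqueous MeCN at 0 °C should add to the exocyclic CH2 and trigger aryl migration with loss of iodobenzene, a known oxidative ring enlargement of exocyclic aryl alkenes, to give (S)-8-(4-hydroxybutan-2-yl)-5,7-dimethoxy-2,2-dimethyl-2H-chromen-3(4H)-one F1. TsNHNH2 in MeOH gives the tosylhydrazone F2. A Bamford–Stevens reaction (NaOMe, diglyme, 140 °C), in which the 1,2-hydrogen shift can only come from C4, gives (3S)-3-(5,7-dimethoxy-2,2-dimethyl-2H-chromen-8-yl)butan-1-ol F3. Dess–Martin oxidation gives (3S)-3-(5,7-dimethoxy-2,2-dimethyl-2H-chromen-8-yl)butanal F4. Addition of 14 and in-flask mesylation and elimination as in step 7, through the lithium alkoxide F5 and the mesylate F6, comes back to the route at 21.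

Step 2. Substitution at the tertiary carbon by a hindered phenoxide may be slow, so that dehydrobromination of 5 and C-alkylation take over. The fallback forms the ether with a bromoester and builds the ketone afterwards. It sets out from 4. Ethyl 2-bromo-2-methylpropanoate with Cs2CO3 in MeCN at reflux (the well-precedented aryloxyisobutyrate alkylation) gives ethyl 2-{2-[(2S)-4-hydroxybutan-2-yl]-3,5-dimethoxyphenoxy}-2-methylpropanoate F7. LiOH in aqueous THF gives 2-{2-[(2S)-4-hydroxybutan-2-yl]-3,5-dimethoxyphenoxy}-2-methylpropanoic acid F8. MeLi (3.2 equiv, THF, 0 °C; ketone synthesis from a lithium carboxylate) comes back to the route at 6.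

Step 1. Facial selectivity may erode through uncatalysed or acid-catalysed background addition, and para-attack or a second arylation of the lactol may compete. The fallback sets the stereocentre by asymmetric conjugate reduction. It sets out from 1. Pechmann condensation with ethyl acetoacetate (H2SO4, 0 °C to rt) gives 5,7-dimethoxy-4-methyl-2H-chromen-2-one F9. CuH-catalysed asymmetric 1,4-reduction (Cu(OAc)2·H2O, the enantiomer of DTBM-SEGPHOS that delivers hydride to the face giving the (S) lactone, (EtO)2MeSiH, t-BuOH, toluene) gives (4S)-5,7-dimethoxy-4-methyl-3,4-dihydro-2H-chromen-2-one F10. LiAlH4 in THF at 0 °C comes back to the route at 4.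

Further compounds

F1 | step 9 | (S)-8-(4-hydroxybutan-2-yl)-5,7-dimethoxy-2,2-dimethyl-2H-chromen-3(4H)-one | OCC[C@H](C)c1c(OC)cc(OC)c2c1OC(C)(C)C(=O)C2
F2 | step 9 | N'-[(S)-8-(4-hydroxybutan-2-yl)-5,7-dimethoxy-2,2-dimethyl-2H-chromen-3(4H)-ylidene]-4-methylbenzenesulfonohydrazide | OCC[C@H](C)c1c(OC)cc(OC)c2c1OC(C)(C)C(=NNS(=O)(=O)c3ccc(C)cc3)C2
F3 | step 9 | (3S)-3-(5,7-dimethoxy-2,2-dimethyl-2H-chromen-8-yl)butan-1-ol | OCC[C@H](C)c1c(OC)cc(OC)c2c1OC(C)(C)C=C2
F4 | step 9 | (3S)-3-(5,7-dimethoxy-2,2-dimethyl-2H-chromen-8-yl)butanal | O=CC[C@H](C)c1c(OC)cc(OC)c2c1OC(C)(C)C=C2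
F5 | step 9 | lithium (3S)-1,3-bis(5,7-dimethoxy-2,2-dimethyl-2H-chromen-8-yl)butan-1-olate (both C1 epimers) | COc1cc(OC)c(C(O[Li])C[C@H](C)c3c(OC)cc(OC)c4c3OC(C)(C)C=C4)c2c1C=CC(C)(C)O2
F6 | step 9 | (3S)-1,3-bis(5,7-dimethoxy-2,2-dimethyl-2H-chromen-8-yl)butyl methanesulfonate (both C1 epimers) | COc1cc(OC)c(C(OS(C)(=O)=O)C[C@H](C)c3c(OC)cc(OC)c4c3OC(C)(C)C=C4)c2c1C=CC(C)(C)O2
F7 | step 2 | ethyl 2-{2-[(2S)-4-hydroxybutan-2-yl]-3,5-dimethoxyphenoxy}-2-methylpropanoate | OCC[C@H](C)c1c(OC(C)(C)C(=O)OCC)cc(OC)cc1OC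
F8 | step 2 | 2-{2-[(2S)-4-hydroxybutan-2-yl]-3,5-dimethoxyphenoxy}-2-methylpropanoic acid | OCC[C@H](C)c1c(OC(C)(C)C(=O)O)cc(OC)cc1OC
F9 | step 1 | 5,7-dimethoxy-4-methyl-2H-chromen-2-one | CC1=CC(=O)Oc2cc(OC)cc(OC)c12
F10 | step 1 | (4S)-5,7-dimethoxy-4-methyl-3,4-dihydro-2H-chromen-2-one | O=C1C[C@H](C)c2c(OC)cc(OC)cc2O1
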